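Labels used throughout: ring A = C1(OAng)–C2(OAc)–C3(OAng)–C4(Me)–C5–C6–C11(Me2); cyclobutane ring C = C4–C5–C6–C7; ring B = C5–C6–C7–C8(=O)–C9–C10(Me).
A direct plan would make ring C first (cyclobutanone A1 from silylated methallyl alcohol and dichloroketene), fuse ring B onto it by an enamine/crotonyl chloride α,α′-annulation to bicyclic dione A2, convert the silyloxymethyl group into an acryloyl group (A3), close ring A last by an iron-hydride-initiated 7-endo radical cyclisation to A4, and then oxidise ring A (enone, CBS reduction, osmylation to diol A5, inversion at C2) before esterification.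
Weak point 1, the ring B annulation A1 → A2: it is unknown on a cyclobutanone enamine, it builds a bridged non-enolisable 1,3-diketone prone to retro-Claisen opening, and it must control face, enantiotopic α-carbon and C- versus O-acylation at once.
Weak point 2, the ring A closure A3 → A4: a tertiary radical on C11 beside the cyclobutane (a cyclobutylcarbinyl radical that can ring-open) would have to close a seven-membered ring in the endo mode, and it is reached only after six protecting-group and redox steps that add three carbons.
Weak point 3, the triol: osmylation anti to the C3 oxygen would set C2 with the wrong configuration (A5), so a cyclic sulfate/acetate inversion would be needed to correct it.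

**Retrosynthetic overview**
The chain C6–C7–C8–C9–C10–C5=C4–C3–C2–C1–C11 is read out of the skeleton: cutting C5–C6 and C4–C7 (rings B and C together) and C6–C11 (ring A) leads to acyclic keto acid 12, whose only stereocentre is C10.
Forward, the acid chloride of 12 gives a vinylketene (C6=C7, C8=CH2) that adds to the 6E alkene C4=C5 in the crossed sense. C6 becomes the ketone bridge of bicyclo[3.1.1]heptan-6-one 15, C4 the quaternary bridge (methyl over ring B), and C10 directs the face.
Ring A then closes by intramolecular aldol of the C11 enolate of the side-chain ketone onto cyclobutanone C6 (face fixed by the tether on C4); the C6 oxygen is removed by Barton–McCombie reduction. Ring order: B + C, then A.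
This avoids any annulation on a cyclobutanone and any radical ring closure beside the four-membered ring. C3, C2, C1 and C11 arrive in one Carroll rearrangement, and the triol is set without inversion (CBS at C1, then osmylation anti to C1–OH gives 1,2-trans-2,3-cis).
12 comes in six steps from an Evans alkylation (C10), an isopropenyl Grignard addition and the Carroll rearrangement.
Key step: step 7

Remark: ethyl (E)-4-bromo-3-methylbut-2-enoate (2) is taken as a purchasable reagent (it is the allylic bromination product of ethyl 3-methylbut-2-enoate).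

**Route**

Step 1
Reactants: 1 (S)-4-benzyl-3-propanoyloxazolidin-2-one; 2 ethyl (E)-4-bromo-3-methylbut-2-enoate
Product: 3 (S)-4-benzyl-3-[(2R,4E)-6-ethoxy-2,4-dimethyl-6-oxohex-4-enoyl]oxazolidin-2-one
Conditions: NaN(SiMe3)2, THF, −78 °C; then 2, −78 → −40 °C
Reagents that add atoms: none
Why: Evans asymmetric alkylation: the chelated Z-sodium enolate is alkylated at CH2Br on the face opposite the benzyl group, which sets C10 as R; the β,β-disubstituted enoate of 2 is a poor Michael acceptor.

Step 2
Reactants: 3 alkylated imide
Product: 4 ethyl (2E,5R)-6-hydroxy-3,5-dimethylhex-2-enoate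
Conditions: NaBH4, THF/H2O, 0 °C → rt
Reagents that add atoms: none
Why: Reductive removal of the auxiliary (hydride attack at the exocyclic imide carbonyl), which leaves the conjugated ester untouched and returns the oxazolidinone.

Step 3
Reactants: 4 hydroxy ester
Product: 5 ethyl (2E,5R)-3,5-dimethyl-6-oxohex-2-enoate
Conditions: TEMPO (10 mol %), PhI(OAc)2, CH2Cl2, rt
Reagents that add atoms: none
Why: TEMPO-catalysed oxidation stops at the aldehyde and should not epimerise the α-stereocentre C10.

Step 4
Reactants: 5 aldehyde; 6 isopropenylmagnesium bromide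
Product: 7 ethyl (2E,5R)-6-hydroxy-3,5,7-trimethylocta-2,7-dienoate (both carbinol epimers)
Conditions: 6 (1.3 equiv), THF, −78 °C; aq. NH4Cl
Reagents that add atoms: none
Why: Grignard addition to the aldehyde, much faster at −78 °C than addition to the conjugated ester; the new carbinol centre (later C5) is a mixture that is erased in step 5.

Step 5
Reactants: 7 allylic alcohol; 8 methyl 4-methyl-3-oxopentanoate
Product: 11 ethyl (2E,5R,6E)-3,5,7,11-tetramethyl-10-oxododeca-2,6-dienoate, via allyl β-keto ester 9 (not isolated), via β-keto acid 10 (not isolated)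
Conditions: 8 (3 equiv), DMAP (10 mol %), xylene, 140 °C with removal of MeOH; then 180 °C (sealed tube)
Reagents that add atoms: none
Why: Carroll rearrangement (transacylation, [3,3] shift of the enol, decarboxylation): the chair transition state with the carbinol substituent equatorial gives the 6E alkene C4=C5 and delivers C3, C2, C1 and the isopropyl carbon C11 in one operation, with C10 untouched.

Step 6
Reactants: 11 keto ester
Product: 12 (2E,5R,6E)-3,5,7,11-tetramethyl-10-oxododeca-2,6-dienoic acid
Conditions: LiOH, THF/MeOH/H2O, 40 °C; then 1 M HCl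
Reagents that add atoms: lithium hydroxide, [Li+].[OH-]
Why: Saponification of the ethyl ester; the ketone and both trisubstituted alkenes are inert.

Step 7
Reactants: 12 keto acid
Product: 15 (1R,2R,5S,7R)-2,7-dimethyl-4-methylidene-7-(4-methyl-3-oxopentyl)bicyclo[3.1.1]heptan-6-one (rings B and C; C6 ketone, C8 methylidene, C4 methyl over ring B, C10 methyl on the side of C6), via acid chloride 13 (not isolated), via vinylketene 14 (not isolated)
Conditions: (COCl)2, PhH, rt, then evaporation; Et3N (3 equiv), PhMe, reflux, slow addition of 13 (final 0.01 M)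
Reagents that add atoms: none
Why: Intramolecular ketene–alkene [2+2] cycloaddition: Et3N removes HCl across the γ-methyl group (cis to the acyl group in the 2E acid chloride) to give vinylketene 14, whose electrophilic central carbon C6 bonds to the less substituted alkene carbon C5 while C7 closes onto C4, the carbon that best carries positive charge; this crossed mode is the known outcome for 3-methyl-2,6-dienoyl chlorides of the geranic and farnesoic type, which give 2-methylidenebicyclo[3.1.1]heptan-6-ones. Ring B closes as a six-membered ring through the C5–C6 bond (three-atom tether C8–C9–C10) and ring C through the second bond C4–C7. The addition is suprafacial on the alkene, so the 6E geometry (methyl cis to C10) places the C4 methyl on the cyclobutane face of C10, over ring B, and the keto chain on the side of C6; C5 and C7 follow from the bridged ring. C10 sets the π-face: in the transition state the tether carbon C9 lies between C4 and C6, and the C10 hydrogen rather than the C10 methyl takes the position beside the cis methyl on C4 (allylic 1,3-strain, which would become a syn-pentane clash in the other diastereomer), so the C10 methyl ends on the side of C6. The step needs methyl versus methylene γ-deprotonation (secured by the 2E geometry), crossed versus fused regiochemistry (trisubstituted alkene, three-atom tether) and cycloaddition versus ketene oligomerisation (slow addition, high dilution); the side-chain ketone should be a spectator.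

Step 8
Reactants: 15 bicyclic diketone
Product: 17 tricyclic S-methyl xanthate (ring A closed; C1 ketone; C6–OC(=S)SCH3 with the oxygen toward ring B; C8 methylidene), via potassium aldolate 16 (not isolated)
Conditions: KN(SiMe3)2 (1.05 equiv), t-BuOH (0.1 equiv), THF (0.005 M), −78 → 0 °C; then CS2; then MeI, 0 °C → rt
Reagents that add atoms: carbon disulfide, S=C=S; iodomethane, CI
Why: Intramolecular aldol addition under equilibrating conditions, with the alkoxide trapped as the xanthate: only the C11 enolate can reach C6 in an unstrained ring (the C2 enolate would build a bicyclo[2.1.1]hexane), it can attack only the face of C6 that carries the tether on C4, and relief of the angle strain of the bridged cyclobutanone carbonyl should drive the ketone–ketone aldol; the tertiary xanthate has no β-hydrogen that can eliminate.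

Step 9
Reactants: 17 tricyclic xanthate
Product: 18 tricyclic ketone (C1 ketone; C2 and C3 methylene; C6–H toward ring B; C8 methylidene)
Conditions: Bu3SnH (2 equiv, 0.3 M), AIBN (cat.), PhMe, 90 °C, stopped at full conversion
Reagents that add atoms: none
Why: Barton–McCombie deoxygenation: the C6 cyclobutyl radical (ring opening is slow for a cyclobutyl, as opposed to a cyclobutylcarbinyl, radical) takes hydrogen on its only open face, because ring A holds C11 on the side of C4; the high stannane concentration should outrun a 1,2-acyl shift.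

Step 10
Reactants: 18 tricyclic ketone
Product: 19 tricyclic enone (C1 ketone conjugated to C2=C3; C8 methylidene)
Conditions: IBX, 4-methoxypyridine N-oxide, DMSO, rt
Reagents that add atoms: none
Why: IBX dehydrogenation of the ketone through its enol, which can form only toward C2 because C11 is quaternary; isolated alkenes are not touched.

Step 11
Reactants: 19 tricyclic enone
Product: 20 tricyclic enedione (C1 enone; C8 ketone)
Conditions: O3, CH2Cl2/MeOH, −78 °C (to first persistent blue); then Me2S, −78 °C → rt
Reagents that add atoms: ozone, [O-][O+]=O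
Why: Ozonolysis: the electron-rich 1,1-disubstituted C8 methylidene reacts far faster than the electron-poor, hindered enone alkene, which unveils the C8 ketone with loss of formaldehyde.

Step 12
Reactants: 20 tricyclic enedione
Product: 21 C8 ethylene ketal of 20 (spiro-1,3-dioxolane at C8)
Conditions: Me3SiOCH2CH2OSiMe3, TMSOTf (5 mol %), CH2Cl2, −78 → −20 °C; pyridine quench
Reagents that add atoms: 1,2-bis(trimethylsilyloxy)ethane, C[Si](C)(C)OCCO[Si](C)(C)C
Why: Aprotic Lewis-acid ketalisation selects the saturated C8 ketone over the conjugated, neopentyl C1 ketone.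

Step 13
Reactants: 21 ketal enone
Product: 22 (1R)-allylic alcohol (C1–OH on the ring A face toward C5; C2=C3; C8 ketal)
Conditions: (S)-2-methyl-CBS-oxazaborolidine (20 mol %), catecholborane, PhMe, −78 °C; MeOH then aq. NaOH work-up
Reagents that add atoms: none
Why: Corey–Bakshi–Shibata reduction under reagent control, needed because ring A lies on a near mirror plane of the skeleton and offers no substrate bias: with quaternary C11 as the large group and the cis-alkenyl carbon C2 as the small one, the (S)-catalyst should give the (1R)-alcohol.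

Step 14
Reactants: 22 allylic alcohol
Product: 23 triol (C1–OH toward C5; C2–OH and C3–OH cis to each other, toward C7; C8 ketal)
Conditions: OsO4 (5 mol %), NMO, acetone/H2O, rt
Reagents that add atoms: N-methylmorpholine N-oxide, C[N+]1([O-])CCOCC1; water, O
Why: Upjohn dihydroxylation: OsO4 adds to the cyclic allylic alcohol anti to the hydroxyl, so the cis-diol at C2 and C3 comes out trans to the C1 oxygen, which is the 1,2-trans-2,3-cis pattern of the target without an inversion step.

Step 15
Reactants: 23 triol
Product: 24 C2 monoacetate (free C1 and C3 hydroxyls; C8 ketal)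
Conditions: Ac2O (1.1 equiv), 2,4,6-collidine, CH2Cl2, −20 °C
Reagents that add atoms: acetic anhydride, CC(=O)OC(C)=O
Why: Selective acylation: the C2 hydroxyl is the only one that is not neopentyl (C1–OH adjoins C11, C3–OH adjoins C4), so one equivalent of anhydride with a hindered base should acetylate it alone.

Step 16
Reactants: 24 diol acetate; 25 angelic acid ((Z)-2-methylbut-2-enoic acid)
Product: 27 triester ketal (C1 and C3 angelates; C2 acetate; C8 ketal), via mixed anhydride 26 (not isolated)
Conditions: 25 (6 equiv), 2,4,6-trichlorobenzoyl chloride, Et3N, PhMe, rt; then 24, PhMe, 80 °C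
Reagents that add atoms: none
Why: Yamaguchi esterification, a protocol under which the (Z)-acid acylates hindered secondary alcohols without isomerising to the tiglate.

Step 17
Reactants: 27 triester ketal
Product: 28 target triester CNP0197834.1
Conditions: pyridinium p-toluenesulfonate (cat.), acetone/H2O, 50 °C
Reagents that add atoms: water, O
Why: Acid-catalysed ketal hydrolysis frees the C8 ketone; the three esters and the Z-alkenes of the angelates should be stable to this weak acid.

**Compound list**

1 | (S)-4-benzyl-3-propanoyloxazolidin-2-one | CCC(=O)N1[C@@H](Cc2ccccc2)COC1=O | starting material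
2 | ethyl (E)-4-bromo-3-methylbut-2-enoate | CCOC(=O)/C=C(\C)CBr | starting material
3 | (S)-4-benzyl-3-[(2R,4E)-6-ethoxy-2,4-dimethyl-6-oxohex-4-enoyl]oxazolidin-2-one | CCOC(=O)/C=C(\C)C[C@@H](C)C(=O)N1[C@@H](Cc2ccccc2)COC1=O | intermediate
4 | ethyl (2E,5R)-6-hydroxy-3,5-dimethylhex-2-enoate | CCOC(=O)/C=C(\C)C[C@@H](C)CO | intermediate
5 | ethyl (2E,5R)-3,5-dimethyl-6-oxohex-2-enoate | CCOC(=O)/C=C(\C)C[C@@H](C)C=O | intermediate
6 | isopropenylmagnesium bromide | CC(=C)[Mg]Br | starting material
7 | ethyl (2E,5R)-6-hydroxy-3,5,7-trimethylocta-2,7-dienoate (both C6 epimers) | CCOC(=O)/C=C(\C)C[C@@H](C)C(O)C(C)=C | intermediate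
8 | methyl 4-methyl-3-oxopentanoate | COC(=O)CC(=O)C(C)C | starting material
9 | 4-methyl-3-oxopentanoate ester of 7 (allyl β-keto ester; formed in the flask) | CCOC(=O)/C=C(\C)C[C@@H](C)C(OC(=O)CC(=O)C(C)C)C(C)=C | intermediate
10 | β-keto acid from the [3,3] shift (2-carboxy derivative of 11 at the carbon next to the ketone; formed in the flask) | CCOC(=O)/C=C(\C)C[C@@H](C)/C=C(\C)CC(C(=O)O)C(=O)C(C)C | intermediate
11 | ethyl (2E,5R,6E)-3,5,7,11-tetramethyl-10-oxododeca-2,6-dienoate | CCOC(=O)/C=C(\C)C[C@@H](C)/C=C(\C)CCC(=O)C(C)C | intermediate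
12 | (2E,5R,6E)-3,5,7,11-tetramethyl-10-oxododeca-2,6-dienoic acid | OC(=O)/C=C(\C)C[C@@H](C)/C=C(\C)CCC(=O)C(C)C | intermediate
13 | (2E,5R,6E)-3,5,7,11-tetramethyl-10-oxododeca-2,6-dienoyl chloride (formed in the flask) | ClC(=O)/C=C(\C)C[C@@H](C)/C=C(\C)CCC(=O)C(C)C | intermediate
14 | (5R,6E)-5,7,11-trimethyl-3-methylidenedodeca-1,6-diene-1,10-dione (vinylketene; formed in the flask) | O=C=CC(=C)C[C@@H](C)/C=C(\C)CCC(=O)C(C)C | intermediate
15 | (1R,2R,5S,7R)-2,7-dimethyl-4-methylidene-7-(4-methyl-3-oxopentyl)bicyclo[3.1.1]heptan-6-one | CC(C)C(=O)CC[C@]2(C)[C@@H]3C(=O)[C@H]2C(=C)C[C@H]3C | intermediate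
16 | potassium aldolate: ring A closed, C1 ketone, C6–OK (formed in the flask) | O=C1CC[C@]2(C)[C@@H]3[C@@]([O-])([C@H]2C(=C)C[C@H]3C)C1(C)C.[K+] | intermediate
17 | tricyclic S-methyl xanthate: C1 ketone, C6–OC(=S)SCH3 toward ring B, C8 methylidene | O=C1CC[C@]2(C)[C@@H]3[C@@](OC(=S)SC)([C@H]2C(=C)C[C@H]3C)C1(C)C | intermediate
18 | tricyclic ketone: C1 ketone, C6–H toward ring B, C8 methylidene | O=C1CC[C@]2(C)[C@@H]3[C@@H]([C@H]2C(=C)C[C@H]3C)C1(C)C | intermediate
19 | tricyclic enone: C1 ketone, C2=C3, C8 methylidene | O=C1C=C[C@]2(C)[C@@H]3[C@@H]([C@H]2C(=C)C[C@H]3C)C1(C)C | intermediate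
20 | tricyclic enedione: C1 enone, C8 ketone | O=C1C=C[C@]2(C)[C@@H]3[C@@H]([C@H]2C(=O)C[C@H]3C)C1(C)C | intermediate
21 | C8 ethylene ketal of 20 | O=C1C=C[C@]2(C)[C@@H]3[C@@H]([C@H]2C4(OCCO4)C[C@H]3C)C1(C)C | intermediate
22 | (1R)-allylic alcohol: C1–OH toward C5, C2=C3, C8 ketal | O[C@@H]1C=C[C@]2(C)[C@@H]3[C@@H]([C@H]2C4(OCCO4)C[C@H]3C)C1(C)C | intermediate
23 | triol: C1–OH toward C5, C2–OH and C3–OH toward C7, C8 ketal | O[C@@H]1[C@@H](O)[C@@H](O)[C@]2(C)[C@@H]3[C@@H]([C@H]2C4(OCCO4)C[C@H]3C)C1(C)C | intermediate
24 | C2 monoacetate of 23 | O[C@@H]1[C@@H](OC(C)=O)[C@@H](O)[C@]2(C)[C@@H]3[C@@H]([C@H]2C4(OCCO4)C[C@H]3C)C1(C)C | intermediate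
25 | angelic acid, (Z)-2-methylbut-2-enoic acid | C/C=C(/C)C(=O)O | starting material
26 | angelic 2,4,6-trichlorobenzoic anhydride (formed in the flask) | C/C=C(/C)C(=O)OC(=O)c1c(Cl)cc(Cl)cc1Cl | intermediate
27 | triester ketal: C1 and C3 angelates, C2 acetate, C8 ketal | C/C=C(/C)C(=O)O[C@@H]1[C@@H](OC(C)=O)[C@@H](OC(=O)/C(C)=C\C)[C@]2(C)[C@@H]3[C@@H]([C@H]2C4(OCCO4)C[C@H]3C)C1(C)C | intermediate
28 | CNP0197834.1: C1 and C3 angelates, C2 acetate, C8 ketone | C/C=C(/C)C(=O)O[C@@H]1[C@@H](OC(C)=O)[C@@H](OC(=O)/C(C)=C\C)[C@]2(C)[C@@H]3[C@@H]([C@H]2C(=O)C[C@H]3C)C1(C)C | target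

Total step count: 17. Longest linear sequence: 17 (steps 1–17 run in one line from 1).

**Steps most likely to fail**

Step 7 (key cycloaddition). The risks are incomplete π-face control by C10, γ-deprotonation at C9 instead of the methyl group (which would lead to the ring-alkene isomer), and ketene oligomerisation. Fallback from 12, back at 15: the dianion of 12 (excess LDA, THF, −78 °C, acetic acid quench) would be protonated at the α-carbon to give the deconjugated acid (5R,6E)-5,7,11-trimethyl-3-methylidene-10-oxododec-6-enoic acid F1. Coupling with pyrrolidine (EDC, HOBt) would give 1-[(5R,6E)-5,7,11-trimethyl-3-methylidene-10-oxododec-6-enoyl]pyrrolidine F2. Tf2O and 2,4,6-collidine in 1,2-dichloroethane would convert the amide (activated much faster than the ketone) into its keteniminium salt by simple α-deprotonation. This cation is more electrophilic than the ketene, should add to C4=C5 at or below room temperature with the same crossed regiochemistry and better face discrimination, and would give the cyclobutaniminium triflate of 15 F3; aqueous NaHCO3 would hydrolyse it to 15.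

Step 8 (aldol ring closure and xanthate formation). The risks are an unfavourable aldol equilibrium (retro-aldol), trapping of free enolate by CS2, and intermolecular aldol. Fallback from 15, back at 17: phenyltrimethylammonium tribromide in THF at 0 °C would brominate the side-chain ketone at its more substituted α-carbon C11 (the cyclobutanone cannot enolise, and tribromide salts spare alkenes) to give (1R,2R,5S,7R)-7-(4-bromo-4-methyl-3-oxopentyl)-2,7-dimethyl-4-methylidenebicyclo[3.1.1]heptan-6-one F4. SmI2 in THF at −78 °C would reduce the C–Br bond to a samarium enolate fixed at C11, which should add to C6 irreversibly at low temperature (samarium Reformatsky-type aldol) to give the free tricyclic aldol F5. KH, CS2 and MeI would then convert it into 17.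

Step 16 (double angeloylation). The risks are migration of the C2 acetyl group to the cis C3 oxygen under the basic, heated conditions, followed by acylation of the freed C2 hydroxyl, and slow acylation of the two neopentyl alcohols. Fallback from 23, back at 28: Et3SiCl and imidazole in DMF at −20 °C would silylate the least hindered hydroxyl to give the C2 triethylsilyl ether of 23 F6. Yamaguchi esterification with angelic acid as in step 16 would give the C1,C3-bis-angelate C2 silyl ether C8 ketal F7, with no acetyl group present to migrate. Aqueous HCl in THF would remove the silyl ether and the ketal together to give the C1,C3-bis-angelate with free C2–OH and C8 ketone F8. Ac2O, DMAP and pyridine at room temperature would then acetylate the unhindered C2 hydroxyl to give 28.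

**Further compounds**

F1 | step 7 | (5R,6E)-5,7,11-trimethyl-3-methylidene-10-oxododec-6-enoic acid | OC(=O)CC(=C)C[C@@H](C)/C=C(\C)CCC(=O)C(C)C
F2 | step 7 | 1-[(5R,6E)-5,7,11-trimethyl-3-methylidene-10-oxododec-6-enoyl]pyrrolidine | O=C(CC(=C)C[C@@H](C)/C=C(\C)CCC(=O)C(C)C)N1CCCC1
F3 | step 7 | cyclobutaniminium triflate of 15 (C6=N+ of pyrrolidinium) | CC(C)C(=O)CC[C@]2(C)[C@@H]3C(=[N+]4CCCC4)[C@H]2C(=C)C[C@H]3C.[O-]S(=O)(=O)C(F)(F)F
F4 | step 8 | (1R,2R,5S,7R)-7-(4-bromo-4-methyl-3-oxopentyl)-2,7-dimethyl-4-methylidenebicyclo[3.1.1]heptan-6-one | CC(C)(Br)C(=O)CC[C@]2(C)[C@@H]3C(=O)[C@H]2C(=C)C[C@H]3C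
F5 | step 8 | free tricyclic aldol: C1 ketone, C6–OH toward ring B, C8 methylidene | O=C1CC[C@]2(C)[C@@H]3[C@@](O)([C@H]2C(=C)C[C@H]3C)C1(C)C
F6 | step 16 | C2 triethylsilyl ether of 23 | O[C@@H]1[C@@H](O[Si](CC)(CC)CC)[C@@H](O)[C@]2(C)[C@@H]3[C@@H]([C@H]2C4(OCCO4)C[C@H]3C)C1(C)C
F7 | step 16 | C1,C3-bis-angelate C2 silyl ether C8 ketal | C/C=C(/C)C(=O)O[C@@H]1[C@@H](O[Si](CC)(CC)CC)[C@@H](OC(=O)/C(C)=C\C)[C@]2(C)[C@@H]3[C@@H]([C@H]2C4(OCCO4)C[C@H]3C)C1(C)C
F8 | step 16 | C1,C3-bis-angelate with free C2–OH and C8 ketone | C/C=C(/C)C(=O)O[C@@H]1[C@@H](O)[C@@H](OC(=O)/C(C)=C\C)[C@]2(C)[C@@H]3[C@@H]([C@H]2C(=O)C[C@H]3C)C1(C)C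
A1 | direct plan | 3-methyl-3-[(tert-butyldiphenylsilyloxy)methyl]cyclobutan-1-one | CC1(CO[Si](c2ccccc2)(c2ccccc2)C(C)(C)C)CC(=O)C1
A2 | direct plan | (1R,4R,5R,7R)-7-[(tert-butyldiphenylsilyloxy)methyl]-4,7-dimethylbicyclo[3.1.1]heptane-2,6-dione | CC(C)(C)[Si](c1ccccc1)(c1ccccc1)OC[C@]2(C)[C@@H]3C(=O)[C@H]2C(=O)C[C@H]3C
A3 | direct plan | acryloyl ketone: C4–C(=O)CH=CH2, C6 isopropylidene, C8 ethylene ketal | C=CC(=O)[C@]2(C)[C@@H]3C(=C(C)C)[C@H]2C4(OCCO4)C[C@H]3C
A4 | direct plan | tricyclic C3 ketone, C8 ethylene ketal | C1CC(=O)[C@]2(C)[C@@H]3[C@@H]([C@H]2C4(OCCO4)C[C@H]3C)C1(C)C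
A5 | direct plan | C1,C2-diol C3 triethylsilyl ether, C2 epimeric to the target, C8 ethylene ketal | O[C@@H]1[C@H](O)[C@@H](O[Si](CC)(CC)CC)[C@]2(C)[C@@H]3[C@@H]([C@H]2C4(OCCO4)C[C@H]3C)C1(C)C
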